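**Retrosynthetic overview**
1. Both C–Br bonds are made last on the closed macrolactone: C6'–Br from a homoallylic C6' alcohol (retentive displacement) and C10'–Br from a C10'–C11' epoxide (SN2 opening).
2. The 15-membered ring is closed by macrolactonisation (C14'–O to the benzoate carbonyl) of a seco acid.
3. The quaternary C7' is set by alkylating a cyclohexenone enolate with a homoallylic iodide (chain built from pent-4-ynal).
4. The carbocycle is the ring of p-cresol: oxidative dearomatisation gives an achiral 4-methoxy-4-methyl dienone, and a Cu-catalysed enantioselective benzyl conjugate addition desymmetrises it (sets C2'); SmI2 later expels the OMe and moves the alkene to C3'=C4'.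
5. Ring order: carbocycle (from the arene) → oxirane → macrolactone.

Assumptions and notation: compounds 1, 3 and 10, the two chiral ligands and the L-fructose-derived Shi ketone are bought; the sense of induction in steps 4 and 5 is assumed as drawn (the ligand antipode is used otherwise). Primed locants: C1' = benzylic CH2; carbocycle C2' (CH–CH2Ar), C3' (C–Me), C4' (=CH), C5' (CH2), C6' (CHBr), C7' (quaternary C–Me); chain C8'–C15' (C10' CHBr, C11' C(OH)Me, C14' CH–O, C15' isopropenyl carbon). Target = (2'R,6'S,7'S,10'R,11'S,14'S).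

**Step 1**
Reactants: 1 4-methylphenol (p-cresol)
Product: 2 4-methoxy-4-methylcyclohexa-2,5-dien-1-one
Conditions: PhI(OAc)2, MeOH, 0 °C to rt
Reagents that add atoms: methanol, CO
Why: Oxidative dearomatisation of a para-alkylphenol by the hypervalent iodine reagent with methanol capture at C4 gives the achiral, mirror-symmetric quinol ether; no stereocentre is formed.

**Step 2**
Reactants: 3 methyl 4-hydroxy-3-methylbenzoate
Product: 4 methyl 4-(methoxymethoxy)-3-methylbenzoate
Conditions: MOMCl, i-Pr2NEt, CH2Cl2, 0 °C to rt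
Reagents that add atoms: chloromethyl methyl ether, COCCl
Why: O-alkylation of the phenol (Williamson type) masks the acidic OH for the organozinc and enolate steps.

**Step 3**
Reactants: 4 methyl 4-(methoxymethoxy)-3-methylbenzoate
Product: 5 methyl 3-(bromomethyl)-4-(methoxymethoxy)benzoate
Conditions: NBS, AIBN (cat.), PhCF3, 85 °C
Reagents that add atoms: N-bromosuccinimide, O=C1CCC(=O)N1Br
Why: Wohl–Ziegler radical bromination at the only benzylic methyl group.

**Step 4 (key step)**
Reactants: 5 methyl 3-(bromomethyl)-4-(methoxymethoxy)benzoate; 2 4-methoxy-4-methylcyclohexa-2,5-dien-1-one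
Product: 9 methyl 4-(methoxymethoxy)-3-{[(1S,2R,6S)-2-methoxy-2,6-dimethyl-5-oxocyclohex-3-en-1-yl]methyl}benzoate, via benzylic zinc bromide 6 (not isolated), via mixed diorganozinc 7 (not isolated), via zinc enolate 8 (not isolated)
Conditions: Zn dust, LiCl, THF, 25 °C; Me3SiCH2Li, −40 °C; 2, Cu(OTf)2 (5 mol %), (R,S,S)-binaphthol bis(1-phenylethyl)phosphoramidite (10 mol %), toluene, −30 °C; then MeI, HMPA, −30 to 0 °C
Reagents that add atoms: iodomethane, CI
Why: Proposed new method: zinc insertion into the benzylic bromide and Zn–Li exchange with Me3SiCH2Li give an ester-tolerant mixed diorganozinc whose benzyl group (CH2SiMe3 is a non-transferred ligand) is delivered by the catalyst from Cu(OTf)2 and the phosphoramidite to one of the two enantiotopic enone β-carbons of 2, which sets C2' and breaks the mirror symmetry (closest known reaction: Cu/phosphoramidite conjugate addition of dialkylzincs to this same dienone), and the zinc enolate is then C-methylated by MeI; the configurations at the OMe carbon and the CHMe carbon are inconsequential because they are erased in steps 10 and 8.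

**Step 5**
Reactants: 10 pent-4-ynal
Product: 12 (3S)-2-methylhept-1-en-6-yn-3-ol, via silyl ether 11 (not isolated)
Conditions: 2-bromopropene, CrCl2 (10 mol %), (R)-valinol-derived oxazoline–sulfonamide ligand (11 mol %), Et3N (20 mol %), NiCl2·(2,9-dimethyl-1,10-phenanthroline) (2 mol %), Mn, TMSCl, LiCl, THF, rt; then 1 M HCl
Reagents that add atoms: 2-bromopropene, C=C(C)Br
Why: Catalytic asymmetric Nozaki–Hiyama–Kishi coupling, in which the alkenyl group is passed from nickel to the CrCl2–ligand complex and adds to one aldehyde face to set C14' (S), with Mn and TMSCl turning the chromium over.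

**Step 6**
Reactants: 12 (3S)-2-methylhept-1-en-6-yn-3-ol
Product: 14 (3S,6E)-2,6-dimethylnona-1,6-diene-3,9-diol, via alkenylalane 13 (not isolated)
Conditions: AlMe3, Cp2ZrCl2 (25 mol %), CH2Cl2, 0 °C to rt; evaporate; n-BuLi, THF–hexane, −78 °C; ethylene oxide, −78 to 0 °C
Reagents that add atoms: trimethylaluminium, C[Al](C)C; ethylene oxide, C1CO1
Why: Negishi zirconium-catalysed syn-carboalumination puts Me on the internal and Al on the terminal alkyne carbon, and the derived alkenyl alanate opens ethylene oxide with retention, so the trisubstituted alkene is E.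

**Step 7**
Reactants: 14 (3S,6E)-2,6-dimethylnona-1,6-diene-3,9-diol
Product: 16 (3S,6E)-9-iodo-2,6-dimethylnona-1,6-dien-3-yl acetate, via iodo alcohol 15 (not isolated)
Conditions: PPh3, I2, imidazole, CH2Cl2, 0 °C; then Ac2O, Et3N, DMAP (cat.), rt
Reagents that add atoms: iodine, II; acetic anhydride, CC(=O)OC(C)=O
Why: Appel-type iodination is selective for the unhindered primary alcohol, and the remaining secondary allylic alcohol is then acetylated in the same flask.

**Step 8**
Reactants: 9 methyl 4-(methoxymethoxy)-3-{[(1S,2R,6S)-2-methoxy-2,6-dimethyl-5-oxocyclohex-3-en-1-yl]methyl}benzoate; 16 (3S,6E)-9-iodo-2,6-dimethylnona-1,6-dien-3-yl acetate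
Product: 17 methyl 3-{[(1S,2R,6S)-6-[(3E,7S)-7-acetoxy-4,8-dimethylnona-3,8-dien-1-yl]-2-methoxy-2,6-dimethyl-5-oxocyclohex-3-en-1-yl]methyl}-4-(methoxymethoxy)benzoate
Conditions: LiN(i-Pr)2, THF, −78 °C; then 16, DMPU, −78 to −10 °C
Reagents that add atoms: none
Why: Only C7' of 9 can be deprotonated (the other α-carbon is vinylic), and the nearly planar cross-conjugated lithium dienolate is alkylated (SN2) by the primary iodide on the face opposite the adjacent C2' benzylic group, which sets the quaternary C7' with the chain trans to CH2Ar.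

**Step 9**
Reactants: 17 (enone with 10',11'-alkene)
Product: 18 methyl 3-{[(1S,2R,6S)-6-{2-[(2S,3S)-3-[(3S)-3-acetoxy-4-methylpent-4-en-1-yl]-3-methyloxiran-2-yl]ethyl}-2-methoxy-2,6-dimethyl-5-oxocyclohex-3-en-1-yl]methyl}-4-(methoxymethoxy)benzoate
Conditions: L-fructose-derived Shi ketone (30 mol %), KHSO5 (as 2KHSO5·KHSO4·K2SO4), K2CO3, Bu4NHSO4, MeCN–dimethoxymethane–aq. Na2B4O7 buffer, 0 °C
Reagents that add atoms: potassium peroxymonosulfate, [K+].[O-]S(=O)(=O)OO
Why: Shi asymmetric epoxidation, in which the chiral dioxirane attacks only the electron-rich trisubstituted E-alkene (the enone and the acetoxy-deactivated 1,1-disubstituted alkene are inert) through the spiro transition state, this catalyst antipode giving the (10'S,11'S)-epoxide.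

**Step 10**
Reactants: 18 (γ-methoxy enone epoxide)
Product: 21 methyl 3-{[(1R,5S,6S)-6-{2-[(2S,3S)-3-[(3S)-3-acetoxy-4-methylpent-4-en-1-yl]-3-methyloxiran-2-yl]ethyl}-5-hydroxy-2,6-dimethylcyclohex-2-en-1-yl]methyl}-4-(methoxymethoxy)benzoate, via samarium dienolate 19 (not isolated), via β,γ-enone 20 (not isolated)
Conditions: SmI2, THF–MeOH, −78 °C; then NaBH4, −78 to −30 °C
Reagents that add atoms: none
Why: Two-electron reduction of the γ-methoxy enone by SmI2 expels methoxide (vinylogous reductive elimination) to a dienolate that is protonated at the α-carbon, placing the alkene at C3'=C4', and NaBH4 then adds hydride axially on the face opposite the axial C7' methyl and the C2' substituent to give the equatorial (6'S)-alcohol, OH cis to the C7' methyl.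

**Step 11**
Reactants: 21 (hydroxy epoxide diester)
Product: 22 3-{[(1R,5S,6S)-5-hydroxy-6-{2-[(2S,3S)-3-[(3S)-3-hydroxy-4-methylpent-4-en-1-yl]-3-methyloxiran-2-yl]ethyl}-2,6-dimethylcyclohex-2-en-1-yl]methyl}-4-(methoxymethoxy)benzoic acid
Conditions: LiOH, THF–MeOH–H2O, 45 °C; then AcOH to pH 5
Reagents that add atoms: lithium hydroxide, [Li+].[OH-]
Why: Saponification cleaves the methyl benzoate and the acetate, while the epoxide, the MOM acetal and the alkenes are stable to base and no epimerisable centre remains.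

**Step 12**
Reactants: 22 (seco acid)
Product: 23 15-membered macrolactone (ester O on C14') with 6'-OH, 10',11'-epoxide and aryl OMOM, (2'R,6'S,7'S,10'S,11'S,14'S)
Conditions: 2-methyl-6-nitrobenzoic anhydride (MNBA), DMAP, CH2Cl2 (2 mM, syringe pump), rt
Reagents that add atoms: none
Why: Shiina macrolactonisation via the mixed anhydride at high dilution, in which only the C14' alcohol can reach the acyl group (the hindered C6' alcohol would need a strained 9-membered ring) and C14' keeps its configuration.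

**Step 13**
Reactants: 23 (macrolactone, 6'-OH, epoxide)
Product: 25 MOM ether of the target, (2'R,6'S,7'S,10'R,11'S,14'S)-6',10'-dibromo-11'-hydroxy macrolactone, via mesylate 24 (not isolated)
Conditions: MsCl, Et3N, CH2Cl2, −20 °C; then Li2NiBr4, THF, 0 to 45 °C
Reagents that add atoms: dilithium tetrabromonickelate, [Li+].[Li+].[Ni+2].[Br-].[Br-].[Br-].[Br-]
Why: Proposed new method: the equatorial homoallylic C6' mesylate ionises with participation of the C3'=C4' π bond to a tertiary cyclopropylcarbinyl cation that bromide re-opens at C6' with net retention (closest known reaction: cholesteryl tosylate to cholesteryl bromide), while the same soft bromide opens the epoxide by SN2 at the less substituted C10' with inversion to the (10'R,11'S)-bromohydrin.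

**Step 14**
Reactants: 25 (MOM ether of the target)
Product: 26 target CNP0213075.1
Conditions: HCl (1.25 M in MeOH), 0 °C to rt
Reagents that add atoms: none
Why: Acid-catalysed acetal exchange removes the phenolic MOM group under conditions that leave the two bromides, the tertiary alcohol, the alkenes and the lactone untouched.

**Compound list**
1 | 4-methylphenol (p-cresol) | Cc1ccc(O)cc1 | starting material
2 | 4-methoxy-4-methylcyclohexa-2,5-dien-1-one | COC1(C)C=CC(=O)C=C1 | intermediate
3 | methyl 4-hydroxy-3-methylbenzoate | COC(=O)c1ccc(O)c(C)c1 | starting material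
4 | methyl 4-(methoxymethoxy)-3-methylbenzoate | COCOc1ccc(cc1C)C(=O)OC | intermediate
5 | methyl 3-(bromomethyl)-4-(methoxymethoxy)benzoate | COCOc1ccc(cc1CBr)C(=O)OC | intermediate
6 | [2-(methoxymethoxy)-5-(methoxycarbonyl)benzyl]zinc bromide | COCOc1ccc(cc1C[Zn]Br)C(=O)OC | intermediate
7 | [2-(methoxymethoxy)-5-(methoxycarbonyl)benzyl][(trimethylsilyl)methyl]zinc | COCOc1ccc(cc1C[Zn]C[Si](C)(C)C)C(=O)OC | intermediate
8 | {[(3S,4R)-4-methoxy-3-{[2-(methoxymethoxy)-5-(methoxycarbonyl)phenyl]methyl}-4-methylcyclohexa-1,5-dien-1-yl]oxy}[(trimethylsilyl)methyl]zinc | CO[C@]1(C)C=CC(O[Zn]C[Si](C)(C)C)=C[C@@H]1Cc2cc(ccc2OCOC)C(=O)OC | intermediate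
9 | methyl 4-(methoxymethoxy)-3-{[(1S,2R,6S)-2-methoxy-2,6-dimethyl-5-oxocyclohex-3-en-1-yl]methyl}benzoate | O=C1C=C[C@@](C)(OC)[C@@H](Cc2cc(ccc2OCOC)C(=O)OC)[C@@H]1C | intermediate
10 | pent-4-ynal | C#CCCC=O | starting material
11 | trimethyl{[(3S)-2-methylhept-1-en-6-yn-3-yl]oxy}silane | C=C(C)[C@@H](O[Si](C)(C)C)CCC#C | intermediate
12 | (3S)-2-methylhept-1-en-6-yn-3-ol | C=C(C)[C@@H](O)CCC#C | intermediate
13 | (E)-alkenyl dimethylalane of 12 (Me on C6, AlMe2 on C7, OAlMe2 on C3) | C=C(C)[C@@H](O[Al](C)C)CC/C(C)=C/[Al](C)C | intermediate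
14 | (3S,6E)-2,6-dimethylnona-1,6-diene-3,9-diol | C=C(C)[C@@H](O)CC/C(C)=C/CCO | intermediate
15 | (3S,6E)-9-iodo-2,6-dimethylnona-1,6-dien-3-ol | C=C(C)[C@@H](O)CC/C(C)=C/CCI | intermediate
16 | (3S,6E)-9-iodo-2,6-dimethylnona-1,6-dien-3-yl acetate | C=C(C)[C@@H](OC(C)=O)CC/C(C)=C/CCI | intermediate
17 | methyl 3-{[(1S,2R,6S)-6-[(3E,7S)-7-acetoxy-4,8-dimethylnona-3,8-dien-1-yl]-2-methoxy-2,6-dimethyl-5-oxocyclohex-3-en-1-yl]methyl}-4-(methoxymethoxy)benzoate | C=C(C)[C@@H](OC(C)=O)CC/C(C)=C/CC[C@]1(C)C(=O)C=C[C@@](C)(OC)[C@H]1Cc1cc(ccc1OCOC)C(=O)OC | intermediate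
18 | (10'S,11'S)-epoxide of 17 (name as in step 9) | C=C(C)[C@@H](OC(C)=O)CC[C@]2(C)O[C@H]2CC[C@]1(C)C(=O)C=C[C@@](C)(OC)[C@H]1Cc1cc(ccc1OCOC)C(=O)OC | intermediate
19 | samarium diiodide dienolate of 20 (O–SmI2 on C6', C5'=C6' and C3'=C4' double bonds) | C=C(C)[C@@H](OC(C)=O)CC[C@]2(C)O[C@H]2CC[C@]1(C)C(O[Sm](I)I)=CC=C(C)[C@H]1Cc1cc(ccc1OCOC)C(=O)OC | intermediate
20 | methyl 3-{[(1R,6S)-6-{2-[(2S,3S)-3-[(3S)-3-acetoxy-4-methylpent-4-en-1-yl]-3-methyloxiran-2-yl]ethyl}-2,6-dimethyl-5-oxocyclohex-2-en-1-yl]methyl}-4-(methoxymethoxy)benzoate | C=C(C)[C@@H](OC(C)=O)CC[C@]2(C)O[C@H]2CC[C@]1(C)C(=O)CC=C(C)[C@H]1Cc1cc(ccc1OCOC)C(=O)OC | intermediate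
21 | (1R,5S,6S)-5-hydroxy analogue of 20 (name as in step 10) | C=C(C)[C@@H](OC(C)=O)CC[C@]2(C)O[C@H]2CC[C@]1(C)[C@@H](O)CC=C(C)[C@H]1Cc1cc(ccc1OCOC)C(=O)OC | intermediate
22 | seco acid (name as in step 11) | C=C(C)[C@@H](O)CC[C@]2(C)O[C@H]2CC[C@]1(C)[C@@H](O)CC=C(C)[C@H]1Cc1cc(ccc1OCOC)C(=O)O | intermediate
23 | macrolactone: target skeleton with 6'-OH in place of Br, a (10'S,11'S)-epoxide in place of the bromohydrin, phenol as MOM ether; (2'R,6'S,7'S,14'S) | C=C(C)[C@@H]3CC[C@]2(C)O[C@H]2CC[C@]1(C)[C@@H](O)CC=C(C)[C@H]1Cc1cc(ccc1OCOC)C(=O)O3 | intermediate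
24 | 6'-O-methanesulfonate of 23 | C=C(C)[C@@H]3CC[C@]2(C)O[C@H]2CC[C@]1(C)[C@@H](OS(C)(=O)=O)CC=C(C)[C@H]1Cc1cc(ccc1OCOC)C(=O)O3 | intermediate
25 | O-(methoxymethyl) ether of the target, (2'R,6'S,7'S,10'R,11'S,14'S) | C=C(C)[C@@H]3CC[C@](C)(O)[C@H](Br)CC[C@]1(C)[C@@H](Br)CC=C(C)[C@H]1Cc1cc(ccc1OCOC)C(=O)O3 | intermediate
26 | CNP0213075.1, (2'R,6'S,7'S,10'R,11'S,14'S) | C=C(C)[C@@H]1CC[C@](C)(O)[C@H](Br)CC[C@@]2(C)[C@H](Cc3cc(ccc3O)C(=O)O1)C(C)=CC[C@@H]2Br | target

**Totals**
Total steps: 14. Longest linear sequence: 10 steps (10 → 26 through steps 5–14; equally 3 → 26 through steps 2–4 and 8–14).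

**Three steps most likely to fail, with fallbacks**

Step 4 (enantioselective benzyl transfer; salts from the zinc reagent may erode ee or the benzyl group may transfer poorly). The fallback replaces the organometallic addition by an organocatalytic desymmetrisation. It sets out from 5 and 2 and returns at 9. Bromide 5 is converted with AgNO2 in Et2O into methyl 4-(methoxymethoxy)-3-(nitromethyl)benzoate F1. A cinchona-derived bifunctional thiourea (10 mol %, toluene) adds F1 to one enone arm of 2 to give the nitro ketone F2. Bu3SnH/AIBN (toluene, 80 °C) removes the benzylic nitro group to give the ketone F3. LiN(i-Pr)2 then MeI methylates F3 at its only enolisable carbon to give 9.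

Step 8 (SN2 alkylation of a hindered tetrasubstituted enolate with an unactivated iodide; O-alkylation or no reaction). The fallback builds the same C7' centre by an aldol reaction, which tolerates hindrance, and attaches the chain by cross-coupling. It sets out from 9 (and 12) and returns at 17. The lithium enolate of 9 adds to acetaldehyde at −78 °C, again anti to the benzylic group, to give the aldol adduct F4. Martin sulfurane dehydrates F4 to the vinyl ketone F5, and 9-BBN hydroborates the vinyl group to the alkylborane F6. Separately, 12 is carboaluminated (AlMe3, Cp2ZrCl2) and quenched with I2 to the vinyl iodide F7, which is acetylated to the acetate F8. B-alkyl Suzuki coupling of F6 with F8 (PdCl2(dppf), Cs2CO3, DMF–H2O) gives 17.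

Step 13 (retentive bromide substitution at the neopentylic C6'; elimination to the diene, ring contraction, or capture at C3' are the dangers). The fallback separates ionisation from bromide delivery. It sets out from 24 and returns at 26. Solvolysis of 24 in NaHCO3-buffered aqueous acetone at 50 °C traps the cation kinetically as the cyclopropylcarbinol F9. Li2NiBr4 then opens the epoxide of F9 to the bromohydrin F10. Finally 48% aqueous HBr with ZnBr2 in Et2O at 0 °C re-opens the cyclopropylcarbinol under thermodynamic control (Julia-type) to the homoallylic 6'-bromide and cleaves the MOM acetal, giving 26 directly. This fallback shares the ionisation step, so it would not cure ring contraction.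

**Further compounds**
F1 | step 4 | methyl 4-(methoxymethoxy)-3-(nitromethyl)benzoate | COCOc1ccc(cc1C[N+](=O)[O-])C(=O)OC
F2 | step 4 | methyl 4-(methoxymethoxy)-3-{[(1R,2R)-2-methoxy-2-methyl-5-oxocyclohex-3-en-1-yl](nitro)methyl}benzoate (nitro-bearing carbon as a mixture) | O=C1C=C[C@@](C)(OC)[C@@H](C([N+](=O)[O-])c2cc(ccc2OCOC)C(=O)OC)C1
F3 | step 4 | methyl 4-(methoxymethoxy)-3-{[(1S,2S)-2-methoxy-2-methyl-5-oxocyclohex-3-en-1-yl]methyl}benzoate | O=C1C=C[C@@](C)(OC)[C@@H](Cc2cc(ccc2OCOC)C(=O)OC)C1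
F4 | step 8 | methyl 3-{[(1S,2R,6R)-6-(1-hydroxyethyl)-2-methoxy-2,6-dimethyl-5-oxocyclohex-3-en-1-yl]methyl}-4-(methoxymethoxy)benzoate (carbinol epimers) | CC(O)[C@]1(C)C(=O)C=C[C@@](C)(OC)[C@H]1Cc1cc(ccc1OCOC)C(=O)OC
F5 | step 8 | methyl 3-{[(1S,2R,6S)-6-ethenyl-2-methoxy-2,6-dimethyl-5-oxocyclohex-3-en-1-yl]methyl}-4-(methoxymethoxy)benzoate | C=C[C@]1(C)C(=O)C=C[C@@](C)(OC)[C@H]1Cc1cc(ccc1OCOC)C(=O)OC
F6 | step 8 | B-alkyl-9-borabicyclo[3.3.1]nonane from F5 (boron on the terminal carbon of the former vinyl group) | C(C[C@]1(C)C(=O)C=C[C@@](C)(OC)[C@H]1Cc1cc(ccc1OCOC)C(=O)OC)B1C2CCCC1CCC2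
F7 | step 8 | (3S,6E)-7-iodo-2,6-dimethylhepta-1,6-dien-3-ol | C=C(C)[C@@H](O)CC/C(C)=C/I
F8 | step 8 | (3S,6E)-7-iodo-2,6-dimethylhepta-1,6-dien-3-yl acetate | C=C(C)[C@@H](OC(C)=O)CC/C(C)=C/I
F9 | step 13 | 4',6'-cyclo-3'-ol (cyclopropylcarbinol) from 24: bicyclo[3.1.0]hexane core, C5'H2 bridge and 3'-OH on the face of the C7' methyl, epoxide and MOM ether intact | C=C(C)[C@@H]3CC[C@]2(C)O[C@H]2CC[C@]1(C)[C@H]4C[C@H]4[C@@](C)(O)[C@H]1Cc1cc(ccc1OCOC)C(=O)O3
F10 | step 13 | (10'R,11'S)-bromohydrin of F9 | C=C(C)[C@@H]3CC[C@](C)(O)[C@H](Br)CC[C@]1(C)[C@H]2C[C@H]2[C@@](C)(O)[C@H]1Cc1cc(ccc1OCOC)C(=O)O3
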